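The methylene bridge is disconnected from C6 of the cyclohexadienone ring, so that both halves derive from one compound, 3-methylphlorobutyrophenone: O-methylation gives aspidinol, whose aryl methyl is the future bridge, and asymmetric dearomative prenylation gives the (R)-dienone with its quaternary C4. The key step unites two natively nucleophilic C–H carbons by oxidation: DDQ takes hydride from the aspidinol methyl, which sits on C1′ ortho to the C2′ hydroxyl and para to the C4′ hydroxyl, to give an o-quinone methide, and the vinylogous-acid carbon C6 of the dienone (between C1=O and C5–OH) adds to it in the same flask. The precursors are thus two unfunctionalised monomers.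

Key step: step 4

Assumption: the sense of induction of the chiral ligand in step 3 cannot be predicted with certainty for this nucleophile, so the (R,R)-ligand is written and its antipode would be used if the first experiment shows the opposite sense; tert-butyl prenyl carbonate is taken as a purchasable reagent.

Step 1
Reactants: 1 2-methylbenzene-1,3,5-triol (2-methylphloroglucinol)
Product: 2 1-(2,4,6-trihydroxy-3-methylphenyl)butan-1-one
Conditions: butyryl chloride (1.1 equiv), AlCl3 (4 equiv), PhNO2/CH2Cl2, 0 → 60 °C; aq. HCl
Reagents that add atoms: butyryl chloride, CCCC(=O)Cl
Why: Friedel–Crafts acylation of the very electron-rich triol, whose two free ring positions are equivalent, and the first acyl group deactivates the ring against a second acylation.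

Step 2
Reactants: 2 1-(2,4,6-trihydroxy-3-methylphenyl)butan-1-one
Product: 3 aspidinol, 1-(2,6-dihydroxy-4-methoxy-3-methylphenyl)butan-1-one
Conditions: Me2SO4 (1.0 equiv), K2CO3 (1.0 equiv), acetone, rt
Reagents that add atoms: dimethyl sulfate, COS(=O)(=O)OC
Why: Williamson-type O-methylation, in which the 4-OH para to the ketone is the most acidic hydroxyl and is not weakened as a nucleophile by the O–H···O=C chelate of the ortho hydroxyls, so one equivalent of base and electrophile should methylate it first.

Step 3
Reactants: 2 1-(2,4,6-trihydroxy-3-methylphenyl)butan-1-one
Product: 4 (R)-2-butanoyl-3,5-dihydroxy-4-methyl-4-(3-methylbut-2-en-1-yl)cyclohexa-2,5-dien-1-one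
Conditions: tert-butyl prenyl carbonate (0.95 equiv), Pd2(dba)3·CHCl3 (2.5 mol%), (1R,2R)-N,N′-bis(2-diphenylphosphinobenzoyl)cyclohexane-1,2-diamine (7.5 mol%), CH2Cl2, 0 °C → rt; NaHCO3 extraction, then HCl
Reagents that add atoms: tert-butyl prenyl carbonate (tert-butyl 3-methylbut-2-en-1-yl carbonate), CC(C)=CCOC(=O)OC(C)(C)C
Why: Pd-catalysed asymmetric allylic alkylation (Tsuji–Trost) in its dearomatising mode, in which the π-prenyl palladium complex is attacked at its CH2 terminus by the methyl-bearing ring carbon C3, the most electron-rich carbon of the phenoxide, to give the chelated β-triketone, and the new quaternary stereocentre is set by the chiral ligand, which differentiates the two enantiotopic faces of the planar nucleophile.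

Step 4
Reactants: 3 aspidinol; 4 (R)-2-butanoyl-3,5-dihydroxy-4-methyl-4-(3-methylbut-2-en-1-yl)cyclohexa-2,5-dien-1-one
Product: 6 elaphopilosin A, via o-quinone methide 5 (not isolated)
Conditions: DDQ (1.0 equiv, slow addition), 3 (1.5 equiv), MeNO2/CH2Cl2, 0 °C → rt
Reagents that add atoms: none
Why: DDQ forms a charge-transfer complex with the electron-rich arene 3 and abstracts hydride from its C-methyl group, which is ortho to one hydroxyl and para to the other, and loss of the phenolic proton gives o-quinone methide 5; the enol of 4 then adds through C6 to the exocyclic CH2 and tautomerisation restores the arene and the vinylogous acid. The closest known reaction types are the DDQ-mediated cross-dehydrogenative coupling of benzylic C–H bonds with 1,3-dicarbonyl compounds and the DDQ generation of o-quinone methides from C-alkyl acylphloroglucinols with trapping in situ. No ring is closed and no stereocentre is formed; the quaternary C4 of 4 is not enolisable and should be carried through unchanged. The step needs oxidation of the methyl of 3 in preference to 4 and to the bridged product, and cross- in preference to homo-coupling: 4 is an electron-poor triketone enol without a benzylic C–H, the oxidant is kept at a low stationary concentration, the excess of 3 shields the bridging CH2 of the product, and C6 of 4 is its only unsubstituted nucleophilic carbon and far more nucleophilic than the single free aryl C–H of 3. An O-alkylated or [4+2] adduct would be an aryl ether or hemiketal isomer that should revert to 5 or open to the C-alkylated triketone under the weakly acidic conditions, so these pathways should funnel to 6.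

Compound list
1 | 2-methylbenzene-1,3,5-triol (2-methylphloroglucinol) | Cc1c(O)cc(O)cc1O | starting material
2 | 1-(2,4,6-trihydroxy-3-methylphenyl)butan-1-one | CCCC(=O)c1c(O)cc(O)c(C)c1O | intermediate
3 | aspidinol, 1-(2,6-dihydroxy-4-methoxy-3-methylphenyl)butan-1-one | CCCC(=O)c1c(O)cc(OC)c(C)c1O | intermediate
4 | (R)-2-butanoyl-3,5-dihydroxy-4-methyl-4-(3-methylbut-2-en-1-yl)cyclohexa-2,5-dien-1-one | CCCC(=O)C1=C(O)[C@](C)(CC=C(C)C)C(O)=CC1=O | intermediate
5 | o-quinone methide, 2-butanoyl-3-hydroxy-5-methoxy-6-methylidenecyclohexa-2,4-dien-1-one | CCCC(=O)C1=C(O)C=C(OC)C(=C)C1=O | intermediate (not isolated)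
6 | elaphopilosin A, (4R)-2-butanoyl-6-[(3-butanoyl-2,4-dihydroxy-6-methoxyphenyl)methyl]-3,5-dihydroxy-4-methyl-4-(3-methylbut-2-en-1-yl)cyclohexa-2,5-dien-1-one | CCCC(=O)C1=C(O)[C@](C)(CC=C(C)C)C(O)=C(Cc2c(OC)cc(O)c(C(=O)CCC)c2O)C1=O | target

Total step count: 4. Longest linear sequence: 3 (steps 1, 3 and 4, or 1, 2 and 4).

Steps most likely to fail

Step 4. The oxidant may attack the enol partner or over-oxidise the doubly activated bridging CH2 of the product, and the quinone methide may be captured by the free aryl position of excess 3 instead of by 4. The fallback separates oxidation from C–C bond formation and sets out from 3. DDQ (1.0 equiv) in MeOH/CH2Cl2 at 0 °C should trap the quinone methide as the benzylic ether 1-[2,6-dihydroxy-4-methoxy-3-(methoxymethyl)phenyl]butan-1-one F1, which is isolated. Heating this ether with 4 in toluene at 80 °C, where the acidity of 4 suffices to ionise the ether, should release methanol and regenerate 5 in the absence of any oxidant. Capture by C6 of 4 brings the route back at 6.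

Step 3. Facial selectivity may be poor, and the π-prenyl complex may attack the unsubstituted C5 or a phenolic oxygen, or prenylate the product a second time. The fallback gives up asymmetric catalysis for a racemic alkylation and a resolution, and sets out from 2. Classical base-mediated dearomative C-alkylation (prenyl bromide, NaOMe, MeOH, 0 °C) should give racemic 2-butanoyl-3,5-dihydroxy-4-methyl-4-(3-methylbut-2-en-1-yl)cyclohexa-2,5-dien-1-one F2, which as a strong vinylogous acid is separated from phenolic regioisomers by bicarbonate extraction. Preparative chromatography on a chiral stationary phase then sets aside (S)-2-butanoyl-3,5-dihydroxy-4-methyl-4-(3-methylbut-2-en-1-yl)cyclohexa-2,5-dien-1-one F3 and returns the route at 4.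

Step 2. Methylation may run on to the dimethyl ether or take place at a chelated ortho hydroxyl. The fallback replaces kinetic selection among three hydroxyls by chelation-controlled deprotection and sets out from 2. Exhaustive methylation (excess Me2SO4, K2CO3, acetone, reflux) should give 1-(2,4,6-trimethoxy-3-methylphenyl)butan-1-one F4. AlCl3 in chlorobenzene at 80 °C should then cleave only the two methoxy groups ortho to the ketone, which are activated through the aluminium chelate, while the para methoxy group survives, and the route is rejoined at 3.

Further compounds
F1 | step 4 | 1-[2,6-dihydroxy-4-methoxy-3-(methoxymethyl)phenyl]butan-1-one | CCCC(=O)c1c(O)cc(OC)c(COC)c1O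
F2 | step 3 | racemic 2-butanoyl-3,5-dihydroxy-4-methyl-4-(3-methylbut-2-en-1-yl)cyclohexa-2,5-dien-1-one | CCCC(=O)C1=C(O)C(C)(CC=C(C)C)C(O)=CC1=O
F3 | step 3 | (S)-2-butanoyl-3,5-dihydroxy-4-methyl-4-(3-methylbut-2-en-1-yl)cyclohexa-2,5-dien-1-one | CCCC(=O)C1=C(O)[C@@](C)(CC=C(C)C)C(O)=CC1=O
F4 | step 2 | 1-(2,4,6-trimethoxy-3-methylphenyl)butan-1-one | CCCC(=O)c1c(OC)cc(OC)c(C)c1OC
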